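(All runs were computed with constants of no real substance, noise included.)

The question is what share of the J in the south-west flask has become E at 6.9 min, and I want that from one number I can check by hand.

| flask | J | Z | time |
|---|---|---|---|
| north-west | 1.00 M | 3.00 M |  |
| west | 0.400 M | 2.40 M |  |
| south-east | 1.00 M | 1.50 M |  |
| north-east | 3.00 M | 3.00 M |  |
| south-west | 0.330 M | 6.00 M | 6.9 min |

| run | time / min | [E] / M |
|---|---|---|
| north-west run | 0.99 | 0.168 |
| north-west run | 2.0 | 0.299 |
| north-west run | 3.0 | 0.421 |
| north-west run | 3.9 | 0.501 |
| north-west run | 4.9 | 0.566 |
| north-west run | 5.9 | 0.633 |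
| north-west run | 6.9 | 0.684 |
| west run | 0.99 | 0.064 |
| west run | 2.0 | 0.118 |
| west run | 3.0 | 0.164 |
| west run | 3.9 | 0.198 |
| west run | 4.9 | 0.227 |
| west run | 5.9 | 0.249 |
| west run | 6.9 | 0.277 |
| south-east run | 0.99 | 0.116 |
| south-east run | 2.0 | 0.212 |
| south-east run | 3.0 | 0.281 |
| south-east run | 3.9 | 0.346 |
| south-east run | 4.9 | 0.395 |
| south-east run | 5.9 | 0.448 |
| south-east run | 6.9 | 0.485 |
| north-east run | 0.99 | 0.401 |
| north-east run | 2.0 | 0.723 |
| north-east run | 3.0 | 0.960 |
| north-east run | 3.9 | 1.135 |
| north-east run | 4.9 | 1.286 |
| north-east run | 5.9 | 1.423 |
| north-east run | 6.9 | 1.524 |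

(each reading ± 0.005 M)

- reaction order in [Z] at the outset, round the charge of the north-west run, defined at two percent of the J turned into E
- reaction order in [J] at the outset, round the charge of the north-west run, defined at two percent of the J turned into E (one fixed amount of E, the same in the runs compared)
- E in the south-west run at 6.9 min, as a share of the J charged

- Overall: J + Z -> E.
- Constant volume, constant temperature.
- The analysis sees a species whether free or bound.
- "The second partner" is Z.
- An order is taken over about fifteen percent of the charge, up and down.

My number is N, the count of lifetimes of J that have passed: N = ln(cJ charged / cJ not yet turned into E), so the share of J not yet turned is exp(−N), and N grows in step with time while the decay stays pseudo-first-order, with cZ close to its charge. The west run, charged with cJ 0.400 M against 0.330 M in the south-west flask, has passed 1.18 lifetimes at 6.9 min. Going from cZ 3.00 M to 1.50 M at equal cJ takes the first reading from 0.168 M to 0.116 M, so I read an order in Z of 0.534. Scaling the west count by the ratio of cZ charges raised to that order, I reckon 1.92 lifetimes of J for the south-west flask in the same time, and this count N gives a share of 85.4%.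

Is one number enough? The same step from the west run gives the north-west run 1.33 lifetimes, a share of 73.5%, but its last reading is 68.4%. That overshoot of 5.1 percentage points is far beyond the scatter. The E made there equals 22.8% of the Z charged, whereas the south-west charge allows 5.50%, so I keep my share for that flask and expect a smaller overshoot.

The forecast gives an order in Z of 0.48 and an order in J of 0.87, and for the south-west flask, “with Z nearly constant”, a share of 82%. Its share is lower than mine, and so is its order in Z.

The flask gives an order in Z of 0.57, an order in J of 0.93 and a south-west share of 84.3%, and that share is 1.85 lifetimes of J against my 1.92.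

    J + Z → E + G (0.1446 M⁻¹ min⁻¹)
    J + Z ⇌ JZ, settled at all times (0.3590 M⁻¹)
    Z + G ⇌ ZG, settled at all times (1.380 M⁻¹)

The pairing of Z with G makes no difference worth counting to that share. In the north-west run, the count scaled from the west run passes at 0.193 min⁻¹, and a quarter of J turned means N = 0.288, so I get 1.49 min; the flask takes 1.56 min.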